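J and D are charged one to one (1.00 equiv of J), and the noon run is this very flask, followed so far. D and J give the product L, the by-product G and a free proton E. Q is a buffer base, Z its acid, and X is J carrying a proton.

| flask | D | J | Q | Z | remark | time |
|---|---|---|---|---|---|---|
| noon | 14 mM | 1 equiv | 3 equiv | 0.10 equiv | the very flask that is asked about, followed so far |  |
| flask | 14 mM | 1.00 equiv | 3.00 equiv | 0.100 equiv |  | 12 h |

noon run (percent of the D charged)

| time / h | D / % | L / % |
|---|---|---|
| 0.333 | 93.7 | 7.3 |
| 0.667 | 88.5 | 12.4 |
| 1.00 | 83.7 | 15.9 |
| 1.33 | 80.3 | 20.7 |
| 1.50 | 78.4 | 22.5 |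
| 2.00 | 73.8 | 25.6 |
| 2.50 | 71.5 | 29.1 |

(readings scatter by 0.5 percentage points)

- E is the free proton; pH is minus the decimal logarithm of its molar concentration
- steps under discussion: D + J <-> E + L + G; X <-> J + E; Z <-> Q + E
- the earlier runs do not show the pH; that part of a forecast is a guess

- part of the D that has reacted at 12 h
- pH of the solution at 12 h

The bench rule for equal charges says that D and J fall together, so the inverse of D climbs in a straight line with time. The reading at 1.00 h gives a slope k = 0.195 h⁻¹, in units of the D charged, and the rule then puts 70.1% of D reacted at 12 h. The border shows in a ratio: from 1.00 h to 2.50 h time grows by a factor 2.50, but the climb of that inverse grows by 2.05. So the rule stops here, and J seems to be lost by a second road.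

Write the balance of J. Charged J is free, or sits as X, or is spent in L. The readings do not show who takes E, so suppose that J takes it, and the proton of Z too. Then X is Z charged plus L, and each L costs two J, which makes J the limiting reagent. The ceiling, the L at which free J reaches zero, is J charged minus Z charged, divided by two: 0.450 equiv per D charged. I expect this flask just under it at 12 h.

The forecast differs, with 38% and pH 7.7: “The sharp early slowdown favours reversibility”.

The flask gives 44.0% and pH 8.35.

    D + J ⇌ E + L + G (K = 1.90 × 10⁻⁵ M, k = 0.00490 M⁻¹ s⁻¹)
    X ⇌ J + E, settled at all times (K = 1.60 × 10⁻¹⁰ M)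
    Z ⇌ Q + E, settled at all times (K = 2.00 × 10⁻⁴ M)

The forward half-life of D, 2.8 h at the charged concentrations, has grown to 140 h at 12.0 h, long against the time. By then 1.9% of the charged J is left free against 56% of the charged D. Against the ceiling of 0.450 equiv, this flask shows 45.0% of D reacted at 120 h. With 0.400 equiv of Z the same balance gives 0.300 equiv, and that flask stands at 29.7% of D reacted at 12 h.

The runs are calculated with made-up constants; scatter was added.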